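The plan rests on opening both left-hand rings, the oxepane and the cyclohexane fused to it, to an acyclic (S,S,S)-bis-epoxide that ends in a (trimethylsilyl)methyl-substituted alkene. The key step exploits the anti relationship, across the former E-epoxide C–C bond (ring-fusion O–CH carbon and methyl-bearing quaternary carbon), of the oxepane O–CMe2 bond and the quaternary C–CH(side chain) bond: one silyl triflate treatment forms that C–O and that C–C bond, closes both rings and sets the quaternary and CH stereocentres. The cis-decalin half comes from (S)-carvone and is joined by Julia–Kocienski olefination, with diimide reduction and desilylation to finish.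

Key step: step 7

Assumption: the enantiomeric (L-fructose-derived) Shi ketone is treated as a purchasable catalyst, and the alkene geometry formed in step 26 is immaterial because that alkene is reduced in step 27. Correction of a descriptor: the silylmethyl alkene is (Z) by CIP rules (CH2SiMe3 outranks the chain carbon), although the CH2O carbon is trans to the main chain.

Step 1
Reactants: 1 methyl acetoacetate; 2 geranyl bromide
Product: 4 methyl (6E)-7,11-dimethyl-3-oxododeca-6,10-dienoate, via acetoacetate dianion 3 (not isolated)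
Conditions: NaH, THF, 0 °C; n-BuLi, 0 °C; then 2, 0 °C; aq. HCl work-up
Reagents that add atoms: none
Why: The sodium lithium dianion of the β-keto ester is alkylated at its more basic terminal carbon by the allylic bromide (acetoacetate dianion γ-alkylation), which leaves the E-alkene untouched.

Step 2
Reactants: 4 methyl (6E)-7,11-dimethyl-3-oxododeca-6,10-dienoate
Product: 6 methyl (2Z,6E)-3-[(diethoxyphosphoryl)oxy]-7,11-dimethyldodeca-2,6,10-trienoate, via sodium enolate 5 (not isolated)
Conditions: NaH, Et2O, 0 °C; ClP(O)(OEt)2, 0 °C → rt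
Reagents that add atoms: diethyl chlorophosphate, CCOP(=O)(Cl)OCC
Why: O-Phosphorylation of the sodium enolate in ether (enol phosphate formation) should give the Z-enol phosphate because the sodium chelate between the two carbonyl oxygens fixes the enolate geometry.

Step 3
Reactants: 6 methyl (2Z,6E)-3-[(diethoxyphosphoryl)oxy]-7,11-dimethyldodeca-2,6,10-trienoate; 7 (trimethylsilyl)methylmagnesium chloride
Product: 8 methyl (2Z,6E)-7,11-dimethyl-3-[(trimethylsilyl)methyl]dodeca-2,6,10-trienoate
Conditions: Ni(acac)2 (cat.), THF, 0 °C → rt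
Reagents that add atoms: none
Why: Nickel-catalysed cross-coupling of the enol phosphate with the Grignard reagent (Kumada-type coupling) replaces the phosphate with retention of alkene geometry, so the CH2SiMe3 group ends cis to the ester.

Step 4
Reactants: 8 methyl (2Z,6E)-7,11-dimethyl-3-[(trimethylsilyl)methyl]dodeca-2,6,10-trienoate
Product: 9 methyl (2Z)-5-[(2S,3S)-3-{2-[(2S)-3,3-dimethyloxiran-2-yl]ethyl}-3-methyloxiran-2-yl]-3-[(trimethylsilyl)methyl]pent-2-enoate
Conditions: ent-Shi ketone (cat.), Oxone, K2CO3, Bu4NHSO4, MeCN–dimethoxymethane/aq. borate–EDTA buffer, 0 °C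
Reagents that add atoms: potassium peroxymonosulfate (Oxone), OOS(=O)(=O)[O-].[K+]
Why: In the Shi epoxidation the chiral dioxirane transfers oxygen to the two electron-rich trisubstituted alkenes through a spiro transition state, the enantiomeric ketone giving the S configuration at all three epoxide carbons, while the conjugated silylmethyl-bearing alkene is too electron-poor to react.

Step 5
Reactants: 9 methyl (2Z)-5-[(2S,3S)-3-{2-[(2S)-3,3-dimethyloxiran-2-yl]ethyl}-3-methyloxiran-2-yl]-3-[(trimethylsilyl)methyl]pent-2-enoate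
Product: 10 (2Z)-5-[(2S,3S)-3-{2-[(2S)-3,3-dimethyloxiran-2-yl]ethyl}-3-methyloxiran-2-yl]-3-[(trimethylsilyl)methyl]pent-2-en-1-ol
Conditions: DIBAL-H, CH2Cl2, −78 °C; Rochelle salt work-up
Reagents that add atoms: none
Why: 1,2-Reduction of the enoate by DIBAL-H at low temperature (hydride reduction of an ester to the allylic alcohol) should spare the trisubstituted epoxides and the allylsilane and keep the alkene geometry.

Step 6
Reactants: 10 (2Z)-5-[(2S,3S)-3-{2-[(2S)-3,3-dimethyloxiran-2-yl]ethyl}-3-methyloxiran-2-yl]-3-[(trimethylsilyl)methyl]pent-2-en-1-ol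
Product: 11 tert-butyldimethylsilyl ether of 10 (all-S bis-epoxy allylsilane, CH2OTBS trans to the main chain)
Conditions: TBSCl, imidazole, CH2Cl2, 0 °C → rt
Reagents that add atoms: tert-butyldimethylsilyl chloride, CC(C)(C)[Si](C)(C)Cl
Why: Silylation of the primary allylic alcohol (silyl ether formation) runs under basic conditions that cannot open the epoxides and gives an oxygen substituent that does not ionise under the Lewis acid of the next step.

Step 7
Reactants: 11 tert-butyldimethylsilyl ether of 10 (all-S bis-epoxy allylsilane)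
Product: 13 (3S,5aS,6R,9aS)-6-({[tert-butyl(dimethyl)silyl]oxy}methyl)-2,2,5a-trimethyl-7-methylidenedecahydro-1-benzoxepin-3-ol, via trimethylsilyl ether 12 (not isolated)
Conditions: TMSOTf, 2,6-di-tert-butyl-4-methylpyridine, CH2Cl2, −78 °C; then K2CO3, MeOH, −78 °C → rt
Reagents that add atoms: none
Why: Me3SiOTf silylates the terminal epoxide, the oxygen of the neighbouring epoxide attacks its tertiary CMe2 carbon to give a bicyclic epoxonium ion, and the allylsilane opens this ion at the methyl-bearing tertiary carbon, the silyl group leaving to give the exocyclic methylene. The closest known reaction type is the Lewis-acid-promoted tandem oxa- and carbacyclisation of 1,5-diepoxides terminated by alkenes or allylsilanes (epoxide-opening cascade). The oxepane closes by 7-endo C–O bond formation and the cyclohexane by 6-endo, chair-like C–C bond formation. The quaternary carbon is set by inversion at the epoxide carbon (anti opening of the E-derived S,S-epoxide), the carbinol and O–CH centres keep their epoxide configuration, and the side-chain CH is set by the chair fold, in which the CH2OTBS group, trans to the ring-forming chain on the alkene, becomes equatorial. The step needs endo regioselectivity at both epoxides, which the tertiary substitution of each attacked carbon should secure, and survival of the allylsilane until the C–C bond forms, which the hindered pyridine base at −78 °C should secure.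

Step 8
Reactants: 13 (3S,5aS,6R,9aS)-6-({[tert-butyl(dimethyl)silyl]oxy}methyl)-2,2,5a-trimethyl-7-methylidenedecahydro-1-benzoxepin-3-ol
Product: 14 7,2′-spiro-oxirane of 13 (epoxide oxygen equatorial, CH2 axial and syn to the C5a methyl)
Conditions: mCPBA, NaHCO3, CH2Cl2, 0 °C
Reagents that add atoms: 3-chloroperoxybenzoic acid, OOC(=O)c1cccc(Cl)c1
Why: Peracid epoxidation (Prilezhaev reaction) of the 1,1-disubstituted alkene should occur from the equatorial α-face because the axial ring-fusion methyl 1,3 to the alkene carbon blocks the axial approach, which places the new C–O bond equatorial.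

Step 9
Reactants: 14 7,2′-spiro-oxirane of 13
Product: 15 (3S,5aS,6R,7S,9aS)-6-({[tert-butyl(dimethyl)silyl]oxy}methyl)-2,2,5a,7-tetramethyldecahydro-1-benzoxepine-3,7-diol
Conditions: LiAlH4, THF, 0 °C → reflux; Fieser work-up
Reagents that add atoms: none
Why: Hydride opens the spiro-epoxide at its unsubstituted CH2 carbon (SN2 reduction of an epoxide), which turns that carbon into the axial methyl and leaves the equatorial tertiary alcohol with the configuration set in step 8.

Step 10
Reactants: 15 (3S,5aS,6R,7S,9aS)-6-({[tert-butyl(dimethyl)silyl]oxy}methyl)-2,2,5a,7-tetramethyldecahydro-1-benzoxepine-3,7-diol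
Product: 16 (3S,5aS,6R,7S,9aS)-6-(hydroxymethyl)-2,2,5a,7-tetramethyldecahydro-1-benzoxepine-3,7-diol
Conditions: TBAF, THF, 0 °C → rt
Reagents that add atoms: none
Why: Fluoride cleaves the only silyl ether in the molecule (desilylation), so no selectivity between protecting groups is required.

Step 11
Reactants: 16 (3S,5aS,6R,7S,9aS)-6-(hydroxymethyl)-2,2,5a,7-tetramethyldecahydro-1-benzoxepine-3,7-diol
Product: 17 (3S,5aS,6S,7S,9aS)-3,7-dihydroxy-2,2,5a,7-tetramethyldecahydro-1-benzoxepine-6-carbaldehyde
Conditions: TEMPO (cat.), PhI(OAc)2, CH2Cl2, rt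
Reagents that add atoms: none
Why: Oxoammonium-mediated oxidation (TEMPO with a hypervalent iodine co-oxidant) is selective for the primary alcohol over the hindered secondary one and cannot touch the tertiary one, and the equatorial aldehyde is the stable epimer.

Step 12
Reactants: 17 (3S,5aS,6S,7S,9aS)-3,7-dihydroxy-2,2,5a,7-tetramethyldecahydro-1-benzoxepine-6-carbaldehyde
Product: 18 (3S,5aS,6S,7S,9aS)-2,2,5a,7-tetramethyl-3,7-bis[(triethylsilyl)oxy]decahydro-1-benzoxepine-6-carbaldehyde
Conditions: TESOTf, 2,6-lutidine, CH2Cl2, −78 → 0 °C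
Reagents that add atoms: triethylsilyl trifluoromethanesulfonate, CC[Si](CC)(CC)OS(=O)(=O)C(F)(F)F
Why: The silyl triflate silylates both the hindered secondary and the tertiary hydroxyl (silyl ether formation) with a non-nucleophilic base, which removes the acidic protons and blocks retro-aldol cleavage of the β-hydroxy aldehyde in the coupling.

Step 13
Reactants: 19 (S)-carvone
Product: 20 (5S)-5-(3-chloroprop-1-en-2-yl)-2-methylcyclohex-2-en-1-one
Conditions: Ca(OCl)2, CO2 (dry ice), CH2Cl2/H2O, 0 °C
Reagents that add atoms: calcium hypochlorite, [Ca+2].[O-]Cl.[O-]Cl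
Why: Hypochlorous acid made in the flask chlorinates the isopropenyl group in an ene-type allylic chlorination with shift of the double bond, and neither the electron-poor enone nor the ring stereocentre takes part.

Step 14
Reactants: 20 (5S)-5-(3-chloroprop-1-en-2-yl)-2-methylcyclohex-2-en-1-one; 21 4,4,5,5-tetramethyl-2-(2-methylprop-1-en-1-yl)-1,3,2-dioxaborolane
Product: 22 (5S)-2-methyl-5-(5-methylhexa-1,4-dien-2-yl)cyclohex-2-en-1-one
Conditions: Pd(PPh3)4 (cat.), K2CO3, THF/H2O, 60 °C
Reagents that add atoms: none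
Why: Suzuki–Miyaura coupling of the allylic chloride with the alkenylboronate passes through a 2-substituted π-allylpalladium whose two termini are equivalent, so the skipped diene should form as one regioisomer.

Step 15
Reactants: 22 (5S)-2-methyl-5-(5-methylhexa-1,4-dien-2-yl)cyclohex-2-en-1-one
Product: 23 (5S)-5-[3-(3,3-dimethyloxiran-2-yl)prop-1-en-2-yl]-2-methylcyclohex-2-en-1-one (both oxirane epimers)
Conditions: mCPBA (1 equiv), NaHCO3, CH2Cl2, −20 °C
Reagents that add atoms: 3-chloroperoxybenzoic acid, OOC(=O)c1cccc(Cl)c1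
Why: Peracid epoxidation (Prilezhaev reaction) selects the most electron-rich trisubstituted alkene over the 1,1-disubstituted and the enone alkenes, and the new stereocentre is not controlled because it is removed in step 19.

Step 16
Reactants: 23 (5S)-5-[3-(3,3-dimethyloxiran-2-yl)prop-1-en-2-yl]-2-methylcyclohex-2-en-1-one
Product: 25 {[(3S)-3-[3-(3,3-dimethyloxiran-2-yl)prop-1-en-2-yl]-6-methylcyclohexa-1,5-dien-1-yl]oxy}trimethylsilane, via lithium dienolate 24 (not isolated)
Conditions: LDA, THF, −78 °C; TMSCl, −78 → 0 °C; pentane, filtration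
Reagents that add atoms: chlorotrimethylsilane, C[Si](C)(C)Cl
Why: Kinetic α′-deprotonation of the enone and O-silylation (silyl enol ether formation) give the cross-conjugated 2-silyloxy diene regiospecifically without opening the epoxide.

Step 17
Reactants: 25 {[(3S)-3-[3-(3,3-dimethyloxiran-2-yl)prop-1-en-2-yl]-6-methylcyclohexa-1,5-dien-1-yl]oxy}trimethylsilane
Product: 26 (4aS,8aR)-7-hydroxy-2,8,8-trimethyl-5-methylidene-4a,5,6,7,8,8a-hexahydronaphthalen-1(4H)-one (cis-fused, both C7 epimers)
Conditions: TiCl4, CH2Cl2, −78 °C, high dilution; aq. NaHCO3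
Reagents that add atoms: none
Why: Lewis-acid activation lets the enol silane carbon open the epoxide at its tertiary carbon (Mukaiyama-type epoxide–enol silane cyclisation, 6-endo at the epoxide), and because the new bond must form on the face that carries the tether from the carvone stereocentre the ring fusion should be cis, while the carbinol centre forms as a mixture that does not matter.

Step 18
Reactants: 26 (4aS,8aR)-7-hydroxy-2,8,8-trimethyl-5-methylidene-4a,5,6,7,8,8a-hexahydronaphthalen-1(4H)-one
Product: 27 O-[(4aS,8aR)-3,1,1-trimethyl-8-methylidene-4-oxo-decalin-type-2-yl] 1H-imidazole-1-carbothioate (imidazolyl thiocarbonate of 26 at C7)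
Conditions: 1,1′-thiocarbonyldiimidazole, DMAP (cat.), 1,2-dichloroethane, 70 °C
Reagents that add atoms: 1,1′-thiocarbonyldiimidazole, S=C(n1ccnc1)n1ccnc1
Why: Thioacylation of the secondary alcohol (first half of a Barton–McCombie deoxygenation) runs under nearly neutral conditions that should not epimerise the ring-fusion carbon next to the ketone.

Step 19
Reactants: 27 imidazolyl thiocarbonate of 26
Product: 28 (4aS,8aR)-2,8,8-trimethyl-5-methylidene-4a,5,6,7,8,8a-hexahydronaphthalen-1(4H)-one
Conditions: Bu3SnH, AIBN, toluene, 100 °C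
Reagents that add atoms: none
Why: Radical chain deoxygenation (Barton–McCombie reaction) replaces the thiocarbonyl ester by hydrogen through a secondary radical that has no fast irreversible cyclisation open to it, which gives the ring CH2 group.

Step 20
Reactants: 28 (4aS,8aR)-2,8,8-trimethyl-5-methylidene-4a,5,6,7,8,8a-hexahydronaphthalen-1(4H)-one
Product: 29 5,2′-spiro-oxirane of 28 (epoxide oxygen on the face of the two ring-fusion hydrogens)
Conditions: mCPBA, NaHCO3, CH2Cl2, 0 °C
Reagents that add atoms: 3-chloroperoxybenzoic acid, OOC(=O)c1cccc(Cl)c1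
Why: Peracid epoxidation (Prilezhaev reaction) attacks only the isolated 1,1-disubstituted alkene and should come from the face of the ring-fusion hydrogens, since the other face is shielded by the axially disposed carbonyl carbon of the cis-fused ring, which sets the carbinol configuration.

Step 21
Reactants: 29 5,2′-spiro-oxirane of 28
Product: 30 1-methylidene analogue of 29 (exocyclic methylene conjugated with the ring alkene)
Conditions: Cp2TiMe2, toluene, 70 °C, dark
Reagents that add atoms: dimethyltitanocene, C[Ti](C)(C1C=CC=C1)C1C=CC=C1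
Why: Petasis methylenation converts the hindered enone carbonyl into the exocyclic methylene without base, so the epimerisable ring-fusion centre next to the ketone is fixed without equilibration.

Step 22
Reactants: 30 1-methylidene analogue of 29
Product: 31 (1S,4aR,8aS)-1,4,4,6-tetramethyl-5-methylidene-1,2,3,4,4a,5,8,8a-octahydronaphthalen-1-ol
Conditions: LiAlH4, THF, 0 °C → rt
Reagents that add atoms: none
Why: Hydride opens the spiro-epoxide at its CH2 carbon (SN2 reduction of an epoxide) and gives the methyl carbinol with the oxygen configuration set in step 20, the diene being inert.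

Step 23
Reactants: 31 (1S,4aR,8aS)-1,4,4,6-tetramethyl-5-methylidene-1,2,3,4,4a,5,8,8a-octahydronaphthalen-1-ol
Product: 33 (1S,4aR,5S,8aS)-5-(hydroxymethyl)-1,4,4,6-tetramethyl-1,2,3,4,4a,5,8,8a-octahydronaphthalen-1-ol, via alkylborane 32 (not isolated)
Conditions: 9-BBN, THF, rt → 50 °C; then NaOH, H2O2, 0 °C
Reagents that add atoms: hydrogen peroxide, OO
Why: Hydroboration–oxidation with the bulky borane puts boron on the terminal carbon of the exocyclic methylene only and delivers hydrogen to the ring carbon from the convex face, the concave face being blocked by the second ring, which sets the side-chain CH cis to the ring-fusion hydrogens and leaves the trisubstituted alkene.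

Step 24
Reactants: 33 (1S,4aR,5S,8aS)-5-(hydroxymethyl)-1,4,4,6-tetramethyl-1,2,3,4,4a,5,8,8a-octahydronaphthalen-1-ol
Product: 34 (1S,4aS,5S,8aS)-1,4,4,6-tetramethyl-5-{[(1-phenyl-1H-tetrazol-5-yl)sulfanyl]methyl}-1,2,3,4,4a,5,8,8a-octahydronaphthalen-1-ol
Conditions: 1-phenyl-1H-tetrazole-5-thiol, PPh3, DIAD, THF, 0 °C
Reagents that add atoms: 1-phenyl-1H-tetrazole-5-thiol, Sc1nnnn1-c1ccccc1
Why: Mitsunobu thioetherification converts only the primary alcohol because the tertiary one is inert to the oxyphosphonium activation.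

Step 25
Reactants: 34 (1S,4aS,5S,8aS)-1,4,4,6-tetramethyl-5-{[(1-phenyl-1H-tetrazol-5-yl)sulfanyl]methyl}-1,2,3,4,4a,5,8,8a-octahydronaphthalen-1-ol
Product: 35 (1S,4aS,5S,8aS)-1,4,4,6-tetramethyl-5-{[(1-phenyl-1H-tetrazol-5-yl)sulfonyl]methyl}-1,2,3,4,4a,5,8,8a-octahydronaphthalen-1-ol
Conditions: (NH4)6Mo7O24·4H2O (cat.), 30% H2O2, EtOH, 0 °C → rt
Reagents that add atoms: hydrogen peroxide, OO
Why: Molybdate-catalysed peroxide oxidation takes the sulfide to the sulfone (sulfide oxidation) without epoxidising the trisubstituted alkene.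

Step 26
Reactants: 35 (1S,4aS,5S,8aS)-1,4,4,6-tetramethyl-5-{[(1-phenyl-1H-tetrazol-5-yl)sulfonyl]methyl}-1,2,3,4,4a,5,8,8a-octahydronaphthalen-1-ol; 18 (3S,5aS,6S,7S,9aS)-2,2,5a,7-tetramethyl-3,7-bis[(triethylsilyl)oxy]decahydro-1-benzoxepine-6-carbaldehyde
Product: 37 E-alkene joining C6 of the bis(triethylsilyl) benzoxepine to C5 of the octahydronaphthalenol through a CH=CH unit, via sulfone dianion 36 (not isolated)
Conditions: KHMDS (2.1 equiv), THF, −78 °C; then 18, −78 °C → rt
Reagents that add atoms: none
Why: In the Julia–Kocienski olefination the α-sulfonyl carbanion adds to the aldehyde and Smiles rearrangement with loss of sulfur dioxide and the tetrazolone gives the 1,2-disubstituted alkene, whose geometry is irrelevant and whose formation touches no stereocentre.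

Step 27
Reactants: 37 E-alkene joining the two halves
Product: 38 3,7-bis(triethylsilyl) ether of the target (silyl ethers on the oxepane secondary oxygen and on the neighbouring cyclohexane tertiary oxygen)
Conditions: TsNHNH2, NaOAc, DME/H2O, 85 °C
Reagents that add atoms: none
Why: Diimide reduction saturates the 1,2-disubstituted alkene much faster than the trisubstituted ring alkene and, being neutral and free of metal, should cause no isomerisation.

Step 28
Reactants: 38 3,7-bis(triethylsilyl) ether of the target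
Product: 39 target
Conditions: TBAF, THF, 50 °C
Reagents that add atoms: none
Why: Fluoride-mediated desilylation removes both triethylsilyl ethers and frees the secondary and tertiary alcohols without acid that could dehydrate the tertiary carbinols.

Compound list

1 | methyl acetoacetate | COC(=O)CC(C)=O | starting material
2 | geranyl bromide | CC(C)=CCC/C(C)=C/CBr | starting material
3 | sodium lithium dianion of methyl acetoacetate | COC([O-])=CC(=C)[O-].[Na+].[Li+] | intermediate
4 | methyl (6E)-7,11-dimethyl-3-oxododeca-6,10-dienoate | COC(=O)CC(=O)CC/C=C(\C)CCC=C(C)C | intermediate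
5 | sodium (Z)-enolate of 4 | COC(=O)/C=C(\[O-])CC/C=C(\C)CCC=C(C)C.[Na+] | intermediate
6 | methyl (2Z,6E)-3-[(diethoxyphosphoryl)oxy]-7,11-dimethyldodeca-2,6,10-trienoate | COC(=O)/C=C(\OP(=O)(OCC)OCC)CC/C=C(\C)CCC=C(C)C | intermediate
7 | (trimethylsilyl)methylmagnesium chloride | C[Si](C)(C)C[Mg]Cl | starting material
8 | methyl (2Z,6E)-7,11-dimethyl-3-[(trimethylsilyl)methyl]dodeca-2,6,10-trienoate | COC(=O)/C=C(\C[Si](C)(C)C)CC/C=C(\C)CCC=C(C)C | intermediate
9 | methyl (2Z)-5-[(2S,3S)-3-{2-[(2S)-3,3-dimethyloxiran-2-yl]ethyl}-3-methyloxiran-2-yl]-3-[(trimethylsilyl)methyl]pent-2-enoate | CC1(C)O[C@H]1CC[C@]2(C)O[C@H]2CC/C(C[Si](C)(C)C)=C/C(=O)OC | intermediate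
10 | (2Z)-5-[(2S,3S)-3-{2-[(2S)-3,3-dimethyloxiran-2-yl]ethyl}-3-methyloxiran-2-yl]-3-[(trimethylsilyl)methyl]pent-2-en-1-ol | CC1(C)O[C@H]1CC[C@]2(C)O[C@H]2CC/C(C[Si](C)(C)C)=C/CO | intermediate
11 | tert-butyldimethylsilyl ether of 10 (all-S bis-epoxy allylsilane) | CC1(C)O[C@H]1CC[C@]2(C)O[C@H]2CC/C(C[Si](C)(C)C)=C/CO[Si](C)(C)C(C)(C)C | intermediate
12 | 3-O-trimethylsilyl ether of 13 | CC(C)(C)[Si](C)(C)OC[C@H]1[C@]2(C)CC[C@H](O[Si](C)(C)C)C(C)(C)O[C@H]2CCC1=C | intermediate
13 | (3S,5aS,6R,9aS)-6-({[tert-butyl(dimethyl)silyl]oxy}methyl)-2,2,5a-trimethyl-7-methylidenedecahydro-1-benzoxepin-3-ol (trans-fused) | CC(C)(C)[Si](C)(C)OC[C@H]1[C@]2(C)CC[C@H](O)C(C)(C)O[C@H]2CCC1=C | intermediate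
14 | 7,2′-spiro-oxirane of 13 (epoxide oxygen equatorial) | CC(C)(C)[Si](C)(C)OC[C@H]1[C@]2(C)CC[C@H](O)C(C)(C)O[C@H]2CC[C@@]13CO3 | intermediate
15 | (3S,5aS,6R,7S,9aS)-6-({[tert-butyl(dimethyl)silyl]oxy}methyl)-2,2,5a,7-tetramethyldecahydro-1-benzoxepine-3,7-diol | CC(C)(C)[Si](C)(C)OC[C@H]1[C@]2(C)CC[C@H](O)C(C)(C)O[C@H]2CC[C@]1(C)O | intermediate
16 | (3S,5aS,6R,7S,9aS)-6-(hydroxymethyl)-2,2,5a,7-tetramethyldecahydro-1-benzoxepine-3,7-diol | OC[C@H]1[C@]2(C)CC[C@H](O)C(C)(C)O[C@H]2CC[C@]1(C)O | intermediate
17 | (3S,5aS,6S,7S,9aS)-3,7-dihydroxy-2,2,5a,7-tetramethyldecahydro-1-benzoxepine-6-carbaldehyde | O=C[C@H]1[C@]2(C)CC[C@H](O)C(C)(C)O[C@H]2CC[C@]1(C)O | intermediate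
18 | (3S,5aS,6S,7S,9aS)-2,2,5a,7-tetramethyl-3,7-bis[(triethylsilyl)oxy]decahydro-1-benzoxepine-6-carbaldehyde | O=C[C@H]1[C@]2(C)CC[C@H](O[Si](CC)(CC)CC)C(C)(C)O[C@H]2CC[C@]1(C)O[Si](CC)(CC)CC | intermediate
19 | (S)-carvone | CC1=CC[C@@H](CC1=O)C(C)=C | starting material
20 | (5S)-5-(3-chloroprop-1-en-2-yl)-2-methylcyclohex-2-en-1-one | CC1=CC[C@@H](CC1=O)C(=C)CCl | intermediate
21 | 4,4,5,5-tetramethyl-2-(2-methylprop-1-en-1-yl)-1,3,2-dioxaborolane | CC(C)=CB1OC(C)(C)C(C)(C)O1 | starting material
22 | (5S)-2-methyl-5-(5-methylhexa-1,4-dien-2-yl)cyclohex-2-en-1-one | CC1=CC[C@@H](CC1=O)C(=C)CC=C(C)C | intermediate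
23 | (5S)-5-[3-(3,3-dimethyloxiran-2-yl)prop-1-en-2-yl]-2-methylcyclohex-2-en-1-one (oxirane epimers) | CC1=CC[C@@H](CC1=O)C(=C)CC2OC2(C)C | intermediate
24 | lithium cross-conjugated dienolate of 23 | CC1=CC[C@@H](C=C1[O-])C(=C)CC2OC2(C)C.[Li+] | intermediate
25 | {[(3S)-3-[3-(3,3-dimethyloxiran-2-yl)prop-1-en-2-yl]-6-methylcyclohexa-1,5-dien-1-yl]oxy}trimethylsilane | CC1=CC[C@@H](C=C1O[Si](C)(C)C)C(=C)CC2OC2(C)C | intermediate
26 | (4aS,8aR)-7-hydroxy-2,8,8-trimethyl-5-methylidene-4a,5,6,7,8,8a-hexahydronaphthalen-1(4H)-one (cis-fused, C7 epimers) | CC1=CC[C@H]2[C@@H](C1=O)C(C)(C)C(O)CC2=C | intermediate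
27 | imidazol-1-yl thiocarbonate of 26 at the C7 oxygen | CC1=CC[C@H]2[C@@H](C1=O)C(C)(C)C(OC(=S)n3ccnc3)CC2=C | intermediate
28 | (4aS,8aR)-2,8,8-trimethyl-5-methylidene-4a,5,6,7,8,8a-hexahydronaphthalen-1(4H)-one (cis-fused) | CC1=CC[C@H]2[C@@H](C1=O)C(C)(C)CCC2=C | intermediate
29 | 5,2′-spiro-oxirane of 28 (oxygen on the face of the ring-fusion hydrogens) | CC1=CC[C@H]2[C@@H](C1=O)C(C)(C)CC[C@@]23CO3 | intermediate
30 | 1-methylidene analogue of 29 | CC1=CC[C@H]2[C@@H](C1=C)C(C)(C)CC[C@@]23CO3 | intermediate
31 | (1S,4aR,8aS)-1,4,4,6-tetramethyl-5-methylidene-1,2,3,4,4a,5,8,8a-octahydronaphthalen-1-ol | CC1=CC[C@H]2[C@@H](C1=C)C(C)(C)CC[C@]2(C)O | intermediate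
32 | B-alkyl-9-BBN adduct of 31 (tertiary oxygen as its 9-BBN borinate) | CC1=CC[C@H]2[C@@H]([C@@H]1CB3C4CCCC3CCC4)C(C)(C)CC[C@]2(C)OB5C6CCCC5CCC6 | intermediate
33 | (1S,4aR,5S,8aS)-5-(hydroxymethyl)-1,4,4,6-tetramethyl-1,2,3,4,4a,5,8,8a-octahydronaphthalen-1-ol | CC1=CC[C@H]2[C@@H]([C@@H]1CO)C(C)(C)CC[C@]2(C)O | intermediate
34 | (1S,4aS,5S,8aS)-1,4,4,6-tetramethyl-5-{[(1-phenyl-1H-tetrazol-5-yl)sulfanyl]methyl}-1,2,3,4,4a,5,8,8a-octahydronaphthalen-1-ol | CC1=CC[C@H]2[C@@H]([C@@H]1CSc3nnnn3-c4ccccc4)C(C)(C)CC[C@]2(C)O | intermediate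
35 | (1S,4aS,5S,8aS)-1,4,4,6-tetramethyl-5-{[(1-phenyl-1H-tetrazol-5-yl)sulfonyl]methyl}-1,2,3,4,4a,5,8,8a-octahydronaphthalen-1-ol | CC1=CC[C@H]2[C@@H]([C@@H]1CS(=O)(=O)c3nnnn3-c4ccccc4)C(C)(C)CC[C@]2(C)O | intermediate
36 | dipotassium salt of 35 (alkoxide and α-sulfonyl carbanion) | CC1=CC[C@H]2[C@@H]([C@@H]1[CH-]S(=O)(=O)c3nnnn3-c4ccccc4)C(C)(C)CC[C@]2(C)[O-].[K+].[K+] | intermediate
37 | E-alkene joining the bis(triethylsilyl) benzoxepine (C6) and the octahydronaphthalenol (C5) | CC1=CC[C@H]2[C@@H]([C@@H]1/C=C/[C@H]1[C@]3(C)CC[C@H](O[Si](CC)(CC)CC)C(C)(C)O[C@H]3CC[C@]1(C)O[Si](CC)(CC)CC)C(C)(C)CC[C@]2(C)O | intermediate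
38 | 3,7-bis(triethylsilyl) ether of the target | CC1=CC[C@H]2[C@@H]([C@@H]1CC[C@H]1[C@]3(C)CC[C@H](O[Si](CC)(CC)CC)C(C)(C)O[C@H]3CC[C@]1(C)O[Si](CC)(CC)CC)C(C)(C)CC[C@]2(C)O | intermediate
39 | target | CC1=CC[C@H]2[C@@H]([C@@H]1CC[C@H]1[C@]3(C)CC[C@H](O)C(C)(C)O[C@H]3CC[C@]1(C)O)C(C)(C)CC[C@]2(C)O | target

Total step count: 28 (12 steps to aldehyde 18, 13 steps to sulfone 35, 3 steps after the union).
Longest linear sequence: 16 steps, from (S)-carvone through steps 13–28.

Steps most likely to fail

Step 7. The cascade may stop after the first ring, the allylsilane may be lost by protodesilylation before the C–C bond forms, or the epoxonium ion may be opened at the wrong carbon. The fallback sets out from 4 and comes back at 13, and it changes the terminating nucleophile to an enol silane, whose carbon is more nucleophilic and cannot lose its silicon before bond formation. Shi epoxidation of 4 with the enantiomeric ketone at pH 8 would give the bis-epoxy β-keto ester F1. TBSOTf and triethylamine at −78 °C would give the Z-silyl enol ether F2, in which the oxygen is blocked so that only carbon can attack. The same silyl triflate cascade, followed by methanolic carbonate, would give the bicyclic β-keto ester F3 with the ester equatorial. Lombardo methylenation (Zn, CH2Br2, TiCl4) of the ring ketone would give the methylidene ester F4, DIBAL-H reduction would give the diol F5, and selective silylation of the primary hydroxyl with TBSCl and imidazole would give 13.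

Step 17. The activated epoxide may rearrange to a ketone by hydride shift or be opened by chloride before the enol silane reaches it, and the silyl enol ether may hydrolyse. The fallback sets out from 22 and comes back at 28, and it replaces the epoxide by a mercurinium ion as the source of the tertiary cation, which also makes the deoxygenation of steps 18 and 19 unnecessary. LDA and TMSCl would convert 22 into the silyl dienol ether F6. Mercury(II) triflate as its N,N-dimethylaniline complex, followed by aqueous sodium chloride, would give the chloromercurio ketone F7; mercurinium formation is reversible at both alkenes, but only the cation at the gem-dimethyl carbon lies within reach of the enol carbon. Reduction of the carbon–mercury bond with Bu3SnH and AIBN would give 28.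

Step 26. Addition of the bulky, stabilised sulfonyl carbanion to the very hindered aldehyde may be slow and reversible, so that enolisation of the aldehyde and loss of the β-silyloxy group compete. The fallback sets out from 33 and comes back at 38, and it replaces the olefination by an irreversible organolithium addition followed by radical deoxygenation. Iodine, triphenylphosphine and imidazole would convert the primary alcohol of 33 into the iodide F8. Excess tert-butyllithium (one equivalent for the hydroxyl, two for the iodine–lithium exchange) and then aldehyde 18 would give the secondary carbinol F9 as a mixture of epimers. Thiocarbonyldiimidazole, which does not acylate the tertiary alcohol, would give the imidazolyl thiocarbonate F10, and Bu3SnH with AIBN would give 38.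

Further compounds

F1 | step 7 | methyl 5-[(2S,3S)-3-{2-[(2S)-3,3-dimethyloxiran-2-yl]ethyl}-3-methyloxiran-2-yl]-3-oxopentanoate | CC1(C)O[C@H]1CC[C@]2(C)O[C@H]2CCC(=O)CC(=O)OC
F2 | step 7 | (Z)-tert-butyldimethylsilyl enol ether of F1 | CC1(C)O[C@H]1CC[C@]2(C)O[C@H]2CC/C(O[Si](C)(C)C(C)(C)C)=C/C(=O)OC
F3 | step 7 | methyl (3S,5aS,6S,9aS)-3-hydroxy-2,2,5a-trimethyl-7-oxodecahydro-1-benzoxepine-6-carboxylate (ester equatorial) | COC(=O)[C@H]1[C@]2(C)CC[C@H](O)C(C)(C)O[C@H]2CCC1=O
F4 | step 7 | 7-methylidene analogue of F3 | COC(=O)[C@H]1[C@]2(C)CC[C@H](O)C(C)(C)O[C@H]2CCC1=C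
F5 | step 7 | 6-(hydroxymethyl)-2,2,5a-trimethyl-7-methylidenedecahydro-1-benzoxepin-3-ol (desilyl 13) | OC[C@H]1[C@]2(C)CC[C@H](O)C(C)(C)O[C@H]2CCC1=C
F6 | step 17 | trimethylsilyl dienol ether of 22 | CC1=CC[C@@H](C=C1O[Si](C)(C)C)C(=C)CC=C(C)C
F7 | step 17 | 7-chloromercurio derivative of 28 | CC1=CC[C@H]2[C@@H](C1=O)C(C)(C)C([Hg]Cl)CC2=C
F8 | step 26 | (1S,4aS,5S,8aS)-5-(iodomethyl)-1,4,4,6-tetramethyl-1,2,3,4,4a,5,8,8a-octahydronaphthalen-1-ol | CC1=CC[C@H]2[C@@H]([C@@H]1CI)C(C)(C)CC[C@]2(C)O
F9 | step 26 | secondary carbinol from addition of lithiated F8 to 18 (carbinol epimers) | CC1=CC[C@H]2[C@@H]([C@@H]1CC(O)[C@H]1[C@]3(C)CC[C@H](O[Si](CC)(CC)CC)C(C)(C)O[C@H]3CC[C@]1(C)O[Si](CC)(CC)CC)C(C)(C)CC[C@]2(C)O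
F10 | step 26 | imidazol-1-yl thiocarbonate of F9 | CC1=CC[C@H]2[C@@H]([C@@H]1CC(OC(=S)n4ccnc4)[C@H]1[C@]3(C)CC[C@H](O[Si](CC)(CC)CC)C(C)(C)O[C@H]3CC[C@]1(C)O[Si](CC)(CC)CC)C(C)(C)CC[C@]2(C)O
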